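The dihydropyranone ring (O1–C2(=O)–C3=C4–C5–C6) is opened at C5–C6 and at the C3=C4 olefin. The key step exploits that C6 is an O-acylated carbinol carbon, allylic to C7=C8 and homoallylic to the cis ring olefin. In one flask, a catalytic Si-face allylation of (E)-enal 10 makes C5–C6 and the C6 stereocentre, the tin alkoxide is capped with acryloyl chloride, and ring-closing metathesis makes C3=C4. Enal 10 already holds the anti C10/C12 diol monoacetate, built from cinnamaldehyde by a boron aldol (C12) and an Evans–Tishchenko hydride relay with acetaldehyde (C10 and the acetate at once).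

Key step: step 5

Numbering: lactone O1, C2 (C=O), C3=C4, C5, C6; side chain C7=C8, C9, C10 (OH), C11, C12 (OAc), C13=C14–Ph.
Assumption: (+)-Ipc2BCl is taken to direct Si-face attack of the methyl ketone enolate on cinnamaldehyde; should the adduct prove antipodal, (−)-Ipc2BCl is used and nothing else changes.

Step 1
Reactants: 1 4,4-dimethoxybutan-2-one; 2 (E)-cinnamaldehyde
Product: 5 (5S,6E)-5-hydroxy-1,1-dimethoxy-7-phenylhept-6-en-3-one, via enol borinate 3 (not isolated), via boron aldolate 4 (not isolated)
Conditions: (+)-Ipc2BCl, Et3N, Et2O, 0 °C; then 2, −78 to −20 °C; H2O2, MeOH, pH 7 buffer, 0 °C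
Reagents that add atoms: none
Why: Boron aldol with a chiral Ipc ligand set (Paterson aldol): Ipc2BCl/Et3N enolises the unhindered CH3 side of 1 to enol borinate 3, which adds to the aldehyde through a cyclic boron transition state in which the Ipc groups select the Si face and so set C12 as S (reagent control), and buffered peroxide then frees 5 from aldolate 4 without acid that would cyclise the hydroxy acetal.

Step 2
Reactants: 5 (5S,6E)-5-hydroxy-1,1-dimethoxy-7-phenylhept-6-en-3-one
Product: 6 (1E,3S,5S)-5-hydroxy-7,7-dimethoxy-1-phenylhept-1-en-3-yl acetate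
Conditions: MeCHO (6 equiv), SmI2 (0.2 equiv), THF, −10 °C
Reagents that add atoms: acetaldehyde, CC=O
Why: Evans–Tishchenko reduction: the samarium-bound C12 alkoxide adds to acetaldehyde and the resulting hemiacetal passes its hydride to the C10 ketone within a chair-like bicyclic transition state, which sets C10 1,3-anti to C12 by substrate control and leaves the acetate on O–C12 and the free hydroxyl on C10 in the same event.

Step 3
Reactants: 6 (1E,3S,5S)-5-hydroxy-7,7-dimethoxy-1-phenylhept-1-en-3-yl acetate
Product: 9 (1E,3S,5S)-7-oxo-1-phenyl-5-(triethylsilyloxy)hept-1-en-3-yl acetate, via TES ether acetal 7 (not isolated), via methoxy-collidinium triflate 8 (not isolated)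
Conditions: TESOTf (3.5 equiv), 2,4,6-collidine (5 equiv), CH2Cl2, 0 °C; then H2O, rt
Reagents that add atoms: triethylsilyl triflate, CC[Si](CC)(CC)OS(=O)(=O)C(F)(F)F; water, O
Why: Silylation and chemoselective acetal cleavage by a silyl triflate with a hindered pyridine: TESOTf first caps the C10 hydroxyl (7), then ionises the dimethyl acetal, whose oxocarbenium ion is trapped by collidine as pyridinium salt 8 and hydrolysed to the aldehyde by water under non-acidic conditions that spare the allylic acetate; no stereocentre is touched.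

Step 4
Reactants: 9 (1E,3S,5S)-7-oxo-1-phenyl-5-(triethylsilyloxy)hept-1-en-3-yl acetate
Product: 10 (1E,3S,5R,7E)-9-oxo-1-phenyl-5-(triethylsilyloxy)nona-1,7-dien-3-yl acetate
Conditions: Ph3P=CHCHO, toluene, 80 °C
Reagents that add atoms: (triphenylphosphoranylidene)acetaldehyde, O=CC=P(c1ccccc1)(c1ccccc1)c1ccccc1
Why: Wittig olefination with a stabilised formyl ylide, which gives the (E)-enal under neutral conditions that do not eliminate the β-silyloxy group; no stereocentre is formed.

Step 5
Reactants: 10 (1E,3S,5R,7E)-9-oxo-1-phenyl-5-(triethylsilyloxy)nona-1,7-dien-3-yl acetate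
Product: 13 (1E,3S,5R,7E)-8-[(2S)-6-oxo-3,6-dihydro-2H-pyran-2-yl]-1-phenyl-5-(triethylsilyloxy)octa-1,7-dien-3-yl acetate, via stannyl ether 11 (not isolated), via triene acrylate 12 (not isolated)
Conditions: (S)-BINOL (20 mol%), Ti(OiPr)4 (20 mol%), 4 Å MS, allylSnBu3, CH2Cl2, −20 °C; then CH2=CHCOCl, 0 °C to rt; concentrate; CH2Cl2 (5 mM), RuCl2(=CHPh)(PCy3)2 (first-generation Grubbs catalyst, 10 mol%), 40 °C
Reagents that add atoms: allyltributylstannane, C=CC[Sn](CCCC)(CCCC)CCCC; acryloyl chloride, C=CC(=O)Cl
Why: Keck asymmetric allylation: the (S)-BINOL–titanium Lewis acid binds the enal carbonyl and allylSnBu3 attacks C6 from the Si face through an open transition state, forming C5–C6 and, on turnover, stannyl ether 11. The Sn–O bond is then acylated by acryloyl chloride without base to give triene ester 12, and the first-generation Grubbs catalyst closes the ring; the closest known chemistry is the stepwise allylation, acryloylation and ring-closing metathesis route to 6-substituted 5,6-dihydropyran-2-ones, telescoped here into one flask. The ring closure is a ring-closing metathesis of the terminal homoallyl olefin onto the acrylate, which forms the six-membered lactone with loss of ethylene and enforces the Z geometry at C3=C4. C6 (S) is set by the catalyst alone, since C10 and C12 are too remote to bias the carbonyl faces. The step needs 1,2- rather than 1,4-addition (normal for Lewis-acid-promoted allylstannane additions to enals), acylation at O–C6 only (the other oxygens are capped as TES ether and acetate), and metathesis at the two monosubstituted olefins only; the rival five-membered butenolide (C3=C7) would need initiation at the acrylate or at the internal C7=C8 olefin, which this catalyst does not do at a useful rate. The Ti(OiPr)4 left from the first stage also keeps the ester carbonyl from chelating the ruthenium carbene.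

Step 6
Reactants: 13 (1E,3S,5R,7E)-8-[(2S)-6-oxo-3,6-dihydro-2H-pyran-2-yl]-1-phenyl-5-(triethylsilyloxy)octa-1,7-dien-3-yl acetate
Product: 14 (1E,3S,5R,7E)-5-hydroxy-8-[(2S)-6-oxo-3,6-dihydro-2H-pyran-2-yl]-1-phenylocta-1,7-dien-3-yl acetate
Conditions: HF·pyridine, pyridine, THF, 0 °C
Reagents that add atoms: none
Why: Fluoride-mediated desilylation under pyridine-buffered conditions, which cleaves the TES ether without base-induced acetyl migration from O–C12 to O–C10 or attack on the unsaturated lactone; no stereocentre is affected.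

Compound list
1 | 4,4-dimethoxybutan-2-one | COC(OC)CC(C)=O | starting material
2 | (E)-cinnamaldehyde | O=C/C=C/c1ccccc1 | starting material
3 | 4,4-dimethoxybut-1-en-2-yl bis[(+)-isopinocampheyl]borinate (enol borinate of 1) | C=C(CC(OC)OC)OB([C@H]1C[C@H]2C[C@@H]([C@@H]1C)C2(C)C)[C@H]1C[C@H]2C[C@@H]([C@@H]1C)C2(C)C | intermediate
4 | bis[(+)-isopinocampheyl]borinate ester of 5 (boron aldolate) | COC(OC)CC(=O)C[C@@H](/C=C/c1ccccc1)OB([C@H]1C[C@H]2C[C@@H]([C@@H]1C)C2(C)C)[C@H]1C[C@H]2C[C@@H]([C@@H]1C)C2(C)C | intermediate
5 | (5S,6E)-5-hydroxy-1,1-dimethoxy-7-phenylhept-6-en-3-one | COC(OC)CC(=O)C[C@H](O)/C=C/c1ccccc1 | intermediate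
6 | (1E,3S,5S)-5-hydroxy-7,7-dimethoxy-1-phenylhept-1-en-3-yl acetate | CC(=O)O[C@H](/C=C/c1ccccc1)C[C@H](O)CC(OC)OC | intermediate
7 | (1E,3S,5S)-7,7-dimethoxy-1-phenyl-5-(triethylsilyloxy)hept-1-en-3-yl acetate | CC(=O)O[C@H](/C=C/c1ccccc1)C[C@H](O[Si](CC)(CC)CC)CC(OC)OC | intermediate
8 | 1-[(3S,5S,6E)-5-acetoxy-1-methoxy-7-phenyl-3-(triethylsilyloxy)hept-6-en-1-yl]-2,4,6-trimethylpyridinium triflate (both configurations at C1) | CC(=O)O[C@H](/C=C/c1ccccc1)C[C@H](O[Si](CC)(CC)CC)CC(OC)[n+]1c(C)cc(C)cc1C.[O-]S(=O)(=O)C(F)(F)F | intermediate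
9 | (1E,3S,5S)-7-oxo-1-phenyl-5-(triethylsilyloxy)hept-1-en-3-yl acetate | CC(=O)O[C@H](/C=C/c1ccccc1)C[C@H](O[Si](CC)(CC)CC)CC=O | intermediate
10 | (1E,3S,5R,7E)-9-oxo-1-phenyl-5-(triethylsilyloxy)nona-1,7-dien-3-yl acetate | CC(=O)O[C@H](/C=C/c1ccccc1)C[C@H](O[Si](CC)(CC)CC)C/C=C/C=O | intermediate
11 | (1E,3S,5R,7E,9S)-1-phenyl-9-(tributylstannyloxy)-5-(triethylsilyloxy)dodeca-1,7,11-trien-3-yl acetate | CC(=O)O[C@H](/C=C/c1ccccc1)C[C@H](O[Si](CC)(CC)CC)C/C=C/[C@@H](O[Sn](CCCC)(CCCC)CCCC)CC=C | intermediate
12 | (1E,3S,5R,7E,9S)-3-acetoxy-1-phenyl-5-(triethylsilyloxy)dodeca-1,7,11-trien-9-yl prop-2-enoate | CC(=O)O[C@H](/C=C/c1ccccc1)C[C@H](O[Si](CC)(CC)CC)C/C=C/[C@@H](OC(=O)C=C)CC=C | intermediate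
13 | (1E,3S,5R,7E)-8-[(2S)-6-oxo-3,6-dihydro-2H-pyran-2-yl]-1-phenyl-5-(triethylsilyloxy)octa-1,7-dien-3-yl acetate | CC(=O)O[C@H](/C=C/c1ccccc1)C[C@H](O[Si](CC)(CC)CC)C/C=C/[C@@H]1CC=CC(=O)O1 | intermediate
14 | (1E,3S,5R,7E)-5-hydroxy-8-[(2S)-6-oxo-3,6-dihydro-2H-pyran-2-yl]-1-phenylocta-1,7-dien-3-yl acetate | CC(=O)O[C@H](/C=C/c1ccccc1)C[C@H](O)C/C=C/[C@@H]1CC=CC(=O)O1 | target

Total step count: 6. Longest linear sequence: 6 (1 to 14).

Steps most likely to fail

Step 5. The telescoped sequence may stall through incomplete turnover or incomplete acylation at the stannyl ether stage, through deactivation of the ruthenium carbene by tin, titanium or BINOL residues, or through eroded Si-face selectivity that leaves a C6 epimer hard to separate because C6 is remote from C10. The fallback sets out from 10 and replaces catalytic Lewis-acid allylation by stoichiometric, reagent-controlled Brown allylboration with every intermediate purified. (−)-Ipc2B(allyl) in Et2O at −78 °C, with NaBO3·4H2O work-up, adds to the Si face through a closed six-membered transition state and gives (1E,3S,5R,7E,9S)-9-hydroxy-1-phenyl-5-(triethylsilyloxy)dodeca-1,7,11-trien-3-yl acetate F1. Acryloyl chloride and Et3N in CH2Cl2 at 0 °C convert F1 into 12, now isolated. Ring-closing metathesis of pure 12 with RuCl2(=CHPh)(PCy3)2 and Ti(OiPr)4 in CH2Cl2 at 40 °C returns to the route at 13.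

Step 1. Enantiofacial discrimination may be incomplete, since methyl ketone Ipc enolates are less selective than ethyl ketone ones. The minor enantiomer would then pass mainly into the C6-epimeric series after step 5, so the desired diastereomer of 13 or 14 would have to be purified by HPLC. The hydroxy acetal may also cyclise onto C8 on acidic silica. The fallback sets out from 1 and uses a catalytic enantioselective Mukaiyama aldol instead of a chiral boron enolate. LiN(iPr)2 and TMSCl in THF at −78 °C give the kinetic enol silane (4,4-dimethoxybut-1-en-2-yloxy)trimethylsilane F2. F2 adds to 2 under a tartaric-acid-derived acyloxyborane catalyst (20 mol%, EtCN, −78 °C; the tartrate antipode that exposes the Si face) to give the silylated aldol (5S,6E)-1,1-dimethoxy-7-phenyl-5-(trimethylsilyloxy)hept-6-en-3-one F3. Methanolysis of F3 (catalytic K2CO3, MeOH, 0 °C) returns to the route at 5.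

Step 3. The collidinium intermediate may collapse by elimination to an enol ether or hydrolyse incompletely, and the one-flask sequence may leave mixtures of silylated and unsilylated material. The fallback sets out from 6 and inverts the order of events, so that no silyl group or pyridinium salt is present when the acetal is opened. Hydrolysis with oxalic acid on wet silica gel in CH2Cl2 at rt gives the β-hydroxy aldehyde (1E,3S,5S)-5-hydroxy-7-oxo-1-phenylhept-1-en-3-yl acetate F4. Silylation of F4 with TESCl and imidazole in DMF at 0 °C returns to the route at 9.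

Further compounds
F1 | step 5 | (1E,3S,5R,7E,9S)-9-hydroxy-1-phenyl-5-(triethylsilyloxy)dodeca-1,7,11-trien-3-yl acetate | CC(=O)O[C@H](/C=C/c1ccccc1)C[C@H](O[Si](CC)(CC)CC)C/C=C/[C@@H](O)CC=C
F2 | step 1 | (4,4-dimethoxybut-1-en-2-yloxy)trimethylsilane | C=C(CC(OC)OC)O[Si](C)(C)C
F3 | step 1 | (5S,6E)-1,1-dimethoxy-7-phenyl-5-(trimethylsilyloxy)hept-6-en-3-one | COC(OC)CC(=O)C[C@@H](/C=C/c1ccccc1)O[Si](C)(C)C
F4 | step 3 | (1E,3S,5S)-5-hydroxy-7-oxo-1-phenylhept-1-en-3-yl acetate | CC(=O)O[C@H](/C=C/c1ccccc1)C[C@H](O)CC=O
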